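The winter run served me as a ruler for Friday's and Sunday's flasks.

| flask | J | L | remark | time |
|---|---|---|---|---|
| winter | 3 M | 21 mol% | run made earlier |  |
| dusk | 3 M | 33 mol% | run made earlier |  |
| Friday's | 3.0 M | 15 mol% |  | 30 min |
| Sunday's | 3.0 M | 15 mol% |  | 40 min |

| run | time / min | Q / % | J / % | E / % |
|---|---|---|---|---|
| winter | 4.00 | 2.3 | 59.4 | 0 |
| winter | 10.0 | 10.2 | 54.2 | 0.5 |
| winter | 20.0 | 18.7 | 47.0 | 1.8 |
| winter | 30.0 | 21.9 | 43.3 | 5.3 |
| dusk | 4.00 | 4.3 | 58.7 | 0.1 |
| dusk | 10.0 | 13.9 | 50.0 | 1.0 |
| dusk | 20.0 | 21.6 | 45.4 | 3.8 |
| dusk | 30.0 | 23.5 | 41.0 | 8.8 |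

(readings scatter by 0.5 percentage points)

- which of these there is most of at the end, counted by the J in it, Friday's (E / J / Q)
- which of these there is most of at the end, counted by the J in it, Sunday's (E / J / Q)
- the largest of these amounts at the end, in percent of the J charged, Friday's
- the largest of these amounts at the end, in percent of the J charged, Sunday's

The steps from J to Q and from Q to E carry X, but J ⇌ D does not: at 4.00 min, J read 59.4% in the winter run and 58.7% in the dusk run. So I expected the pace of the two steps with X, not the fall of J into D, to follow the charge of J times the loading of L. I folded the givens into N, a time normalisation: charge of J times loading times time, divided by the same product at the winter run's last reading. Friday's flask has N = 0.714 and Sunday's has N = 0.952.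

If equal N means equal progress, Friday's flask reads as the winter run at 21.4 min and Sunday's at 28.6 min. Interpolating the winter readings, I got J 46.5% over Q 19.2% for Friday's, and J 43.8% over Q 21.4% for Sunday's.

Was one number enough? The dusk run at 20.0 min has N = 1.05, close to the winter run's last reading. Q agreed, 21.6% against 21.9%, but J read 45.4% against 43.3%, so I trusted my J figures to about that gap.

The forecast gave J at 45.8% for Friday's and J at 43% for Sunday's: “Free J therefore remains largest in both”. My figures stood higher on both.

Friday's flask gave J at 45.8%, and Sunday's gave J at 43.7%.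

    J + X ⇌ Q + X, rate k1*[J]*[X] forward; the back reaction follows from the equilibrium constant (K = 0.630, k = 0.180 M⁻¹ min⁻¹)
    Q + X ⇌ E + X, rate k2*[X]*[Q] forward; the back reaction follows from the equilibrium constant (K = 2.00, k = 0.0520 M⁻¹ min⁻¹)
    J ⇌ D (K = 0.660, k = 0.340 min⁻¹)
    L ⇌ X (K = 0.810, k = 0.0540 min⁻¹)

The forecast's choice of J turned over in the longer run: after 300 min, Friday's flask held E 30.9% against J 30.4%. The neighbouring flask was Friday's recipe with 38 mol% of L, which raised N from 0.714 to 1.81. That lies beyond the dusk run's last reading at N = 1.57, so I read J close to 41.0% and E beyond 8.8%. That neighbouring flask held J 40.5% and E 9.72%.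

Readings and results are calculated with made-up constants; the scatter is artificial.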